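**Plan**

- Retrosynthesis: cut the 7-O–S bond and the 4'-O-benzyl bond; then C7–C8 of ring A (Claisen); then C5–C6 (two-carbon extension of a pyranone-3-carboxylic acid); then C4–C4a and O1–C2 of ring C; finally C2–C1' (aryl–alkyne bond).
- Forward: aryl–alkyne coupling, ring C as a 4-pyranone from tert-butyl acetoacetate and the arylpropioloyl chloride, chain extension to the β-keto ester, ring A by Claisen folding, 7-O-sulfation, debenzylation.
- Enabling feature: ring A carries oxygen on C5, C7 and C8a in the 1,3,5 (acetate) pattern. C5–C6–C7 can therefore be a β-keto ester chain on C4a, and C8 a methyl group on C8a of ring C, acidified through C8a=C4a–C4=O.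
- Stereochemistry: the target has no stereocentre. The control elements are regiochemical: an acetoacetate with a single ketone fixes the sense of ring C closure, and the chelated 5-OH leaves only the 7-OH open to sulfation.

Key step: step 6

Assumption: sulfates 15 and 16 are written as the free hydrogen sulfates of the target formula; in the flask and on isolation they would be the triethylammonium (or, after ion exchange, sodium) salts.

**Route**

Step 1
Reactants: 1 1-(benzyloxy)-4-iodobenzene; 2 propiolic acid
Product: 3 3-[4-(benzyloxy)phenyl]prop-2-ynoic acid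
Conditions: Pd(PPh3)4 (cat.), DBU, DMSO, rt; aq. HCl work-up
Reagents that add atoms: none
Why: Copper-free Sonogashira coupling of an aryl iodide with the DBU salt of propiolic acid; at room temperature the carboxyl group should be kept, since the decarboxylative second coupling needs heating.

Step 2
Reactants: 3 3-[4-(benzyloxy)phenyl]prop-2-ynoic acid
Product: 4 3-[4-(benzyloxy)phenyl]prop-2-ynoyl chloride
Conditions: (COCl)2, DMF (cat.), CH2Cl2, 0 °C to rt; evaporate, use crude
Reagents that add atoms: oxalyl chloride, ClC(=O)C(=O)Cl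
Why: Acid chloride formation through the Vilsmeier-type chloroiminium salt under cold, near-neutral conditions, which should keep HCl addition to the triple bond low.

Step 3
Reactants: 4 3-[4-(benzyloxy)phenyl]prop-2-ynoyl chloride; 5 tert-butyl acetoacetate
Product: 7 tert-butyl 6-[4-(benzyloxy)phenyl]-2-methyl-4-oxo-4H-pyran-3-carboxylate, via C-acylated ynone 6 (not isolated)
Conditions: MgCl2, pyridine, CH2Cl2, 0 °C to rt; 1 M HCl wash; then Et3N (cat.), CH2Cl2, rt
Reagents that add atoms: none
Why: C-acylation of the β-keto ester as the chelate it forms with MgCl2 (Rathke conditions), followed by 6-endo-dig oxa-Michael addition of the acetyl enol oxygen to the ynone, the classical way from acetoacetates and arylpropioloyl chlorides to 4-pyranone-3-carboxylates; only one ketone oxygen is present, so the methyl group must end up beside the ester.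

Step 4
Reactants: 7 tert-butyl 6-[4-(benzyloxy)phenyl]-2-methyl-4-oxo-4H-pyran-3-carboxylate
Product: 8 6-[4-(benzyloxy)phenyl]-2-methyl-4-oxo-4H-pyran-3-carboxylic acid
Conditions: TFA, CH2Cl2, 0 °C to rt
Reagents that add atoms: none
Why: Acidolysis of the tert-butyl ester with loss of isobutene avoids hydroxide, which would open the pyranone, and should leave the aryl benzyl ether intact; the acid sits on an sp2 carbon and is not expected to decarboxylate.

Step 5
Reactants: 8 6-[4-(benzyloxy)phenyl]-2-methyl-4-oxo-4H-pyran-3-carboxylic acid; 9 potassium methyl malonate (KO2CCH2CO2Me)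
Product: 12 methyl 3-{6-[4-(benzyloxy)phenyl]-2-methyl-4-oxo-4H-pyran-3-yl}-3-oxopropanoate, via acyl imidazolide 10 (not isolated), via acylmalonic half ester 11 (not isolated)
Conditions: CDI, THF, rt; then 9, MgCl2, Et3N, MeCN, rt to 40 °C; 1 M HCl work-up
Reagents that add atoms: none
Why: Masamune-type decarboxylative Claisen chain extension: the imidazolide is C-acylated by the malonate half-ester enolate generated with MgCl2 and Et3N, and the acylmalonic acid loses CO2 on acidification; the conditions are mild and poorly nucleophilic toward the pyranone.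

Step 6
Reactants: 12 methyl 3-{6-[4-(benzyloxy)phenyl]-2-methyl-4-oxo-4H-pyran-3-yl}-3-oxopropanoate
Product: 14 2-[4-(benzyloxy)phenyl]-5,7-dihydroxy-4H-chromen-4-one, via trione tautomer 13 (not isolated)
Conditions: Mg(OMe)2 (excess), MeOH, reflux; then 1 M HCl
Reagents that add atoms: none
Why: Proposed new method: Mg(OMe)2 turns the β-keto ester into its chelate, and proton exchange in methanol gives access to the tautomeric anion in which the methyl group on C8a is deprotonated (it is vinylogous to the C4 carbonyl through C8a=C4a and, while the chain is in its keto form, to the C5 carbonyl as well) and the ester is activated by the metal; this carbanion (C8) adds to the ester carbonyl (C7), methoxide leaves, and trione 13 enolises twice to aromatic ring A, whose phenoxide should make the sequence irreversible. The closest known reactions are the Claisen cyclisation of 3,5,7-triketo esters to acylphloroglucinols with Mg(OMe)2, the aldol and acylation chemistry of 2-methyl-4-pyranone carbanions and the Staunton–Weinreb annulation of toluate carbanions, none of which joins a pyranone methyl group to a chain ester in this way. Ring A closes in the 6-exo-trig mode, the C8a=C4a double bond of ring C holding the methyl group and the acyl chain cis and within reach. No stereocentre is formed. The step needs C7 to be the only electrophile that C8 can reach and ring C to survive: attack at the C5 ketone would give a four-membered ring and is excluded, retro-Claisen loss of the chain is held back because the chain rests as its chelated enolate, and methoxide addition at C8a is reversible in dry methanol and is drained by the aromatisation. Methoxide is chosen because it matches the methyl ester, so exchange at C7 changes nothing.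

Step 7
Reactants: 14 2-[4-(benzyloxy)phenyl]-5,7-dihydroxy-4H-chromen-4-one
Product: 15 2-[4-(benzyloxy)phenyl]-5-hydroxy-4-oxo-4H-chromen-7-yl hydrogen sulfate
Conditions: SO3·NMe3, Et3N, DMF, 40 °C
Reagents that add atoms: sulfur trioxide–trimethylamine complex, C[N+](C)(C)S(=O)(=O)[O-]
Why: O-sulfation of a phenol with an amine–SO3 complex; the 7-OH is the most acidic and the only free hydroxyl, since the 5-OH is tied up in a hydrogen bond to the C4 carbonyl and the 4'-OH is benzylated, so monosulfation at O7 is expected.

Step 8
Reactants: 15 2-[4-(benzyloxy)phenyl]-5-hydroxy-4-oxo-4H-chromen-7-yl hydrogen sulfate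
Product: 16 apigenin 7-sulfate
Conditions: H2 (1 atm), 10% Pd/C, MeOH–THF, rt
Reagents that add atoms: none
Why: Hydrogenolysis of the aryl benzyl ether; under neutral conditions at atmospheric pressure the aryl sulfate salt and the C2=C3 bond of the flavone (a vinylogous ester) should both be left alone.

**Compound list**

1 | 1-(benzyloxy)-4-iodobenzene | Ic1ccc(OCc2ccccc2)cc1 | starting material
2 | propiolic acid | C#CC(=O)O | starting material
3 | 3-[4-(benzyloxy)phenyl]prop-2-ynoic acid | O=C(O)C#Cc1ccc(OCc2ccccc2)cc1 | intermediate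
4 | 3-[4-(benzyloxy)phenyl]prop-2-ynoyl chloride | O=C(Cl)C#Cc1ccc(OCc2ccccc2)cc1 | intermediate
5 | tert-butyl acetoacetate | CC(=O)CC(=O)OC(C)(C)C | starting material
6 | tert-butyl 2-acetyl-5-[4-(benzyloxy)phenyl]-3-oxopent-4-ynoate (C-acylated ynone, not isolated) | CC(=O)C(C(=O)OC(C)(C)C)C(=O)C#Cc1ccc(OCc2ccccc2)cc1 | intermediate
7 | tert-butyl 6-[4-(benzyloxy)phenyl]-2-methyl-4-oxo-4H-pyran-3-carboxylate | CC(C)(C)OC(=O)c1c(C)oc(-c2ccc(OCc3ccccc3)cc2)cc1=O | intermediate
8 | 6-[4-(benzyloxy)phenyl]-2-methyl-4-oxo-4H-pyran-3-carboxylic acid | O=C(O)c1c(C)oc(-c2ccc(OCc3ccccc3)cc2)cc1=O | intermediate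
9 | potassium methyl malonate (potassium 3-methoxy-3-oxopropanoate) | COC(=O)CC(=O)[O-].[K+] | starting material
10 | 6-[4-(benzyloxy)phenyl]-3-(1H-imidazole-1-carbonyl)-2-methyl-4H-pyran-4-one (acyl imidazolide, not isolated) | O=C(c1c(C)oc(-c2ccc(OCc3ccccc3)cc2)cc1=O)n1ccnc1 | intermediate
11 | 2-{6-[4-(benzyloxy)phenyl]-2-methyl-4-oxo-4H-pyran-3-carbonyl}-3-methoxy-3-oxopropanoic acid (acylmalonic half ester, not isolated) | COC(=O)C(C(=O)O)C(=O)c1c(C)oc(-c2ccc(OCc3ccccc3)cc2)cc1=O | intermediate
12 | methyl 3-{6-[4-(benzyloxy)phenyl]-2-methyl-4-oxo-4H-pyran-3-yl}-3-oxopropanoate | COC(=O)CC(=O)c1c(C)oc(-c2ccc(OCc3ccccc3)cc2)cc1=O | intermediate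
13 | 2-[4-(benzyloxy)phenyl]-4H-chromene-4,5,7(6H,8H)-trione (trione tautomer, not isolated) | O=C1CC(=O)c2c(C1)oc(-c1ccc(OCc3ccccc3)cc1)cc2=O | intermediate
14 | 2-[4-(benzyloxy)phenyl]-5,7-dihydroxy-4H-chromen-4-one | O=c1cc(-c2ccc(OCc3ccccc3)cc2)oc2cc(O)cc(O)c12 | intermediate
15 | 2-[4-(benzyloxy)phenyl]-5-hydroxy-4-oxo-4H-chromen-7-yl hydrogen sulfate | O=c1cc(-c2ccc(OCc3ccccc3)cc2)oc2cc(OS(=O)(=O)O)cc(O)c12 | intermediate
16 | apigenin 7-sulfate (5-hydroxy-2-(4-hydroxyphenyl)-4-oxo-4H-chromen-7-yl hydrogen sulfate) | O=c1cc(-c2ccc(O)cc2)oc2cc(OS(=O)(=O)O)cc(O)c12 | target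

**Step count and risks**

Total steps: 8. Longest linear sequence: 8 steps (1 to 16).

Steps most likely to fail:

1. Step 6 (Proposed new method). Methoxide may open ring C at C8a faster than the methyl group is deprotonated, after which the freed polyketone could refold along other aldol and Claisen paths. The chain may also be lost by retro-Claisen cleavage, or the chelated enolate may simply not react. The fallback uses known chemistry: ring A is taken from phloroglucinol and ring C is closed last. It sets out from 4 and returns at 14. Chloride 4 is converted with MeNHOMe·HCl and pyridine into the Weinreb amide 3-[4-(benzyloxy)phenyl]-N-methoxy-N-methylprop-2-ynamide F1. Phloroglucinol is protected with MOMCl and iPr2NEt as 1,3,5-tris(methoxymethoxy)benzene F2, which n-BuLi in THF at 0 °C lithiates between two of its ether groups to give [2,4,6-tris(methoxymethoxy)phenyl]lithium F3. Addition of F3 to F1 at −78 °C should give the ynone 3-[4-(benzyloxy)phenyl]-1-[2,4,6-tris(methoxymethoxy)phenyl]prop-2-yn-1-one F4. HCl in methanol removes the three acetal groups to give 3-[4-(benzyloxy)phenyl]-1-(2,4,6-trihydroxyphenyl)prop-2-yn-1-one F5. Catalytic DMAP in DMF then closes F5 in the 6-endo-dig sense to 14.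

2. Step 3. The acid chloride may acylate on oxygen, chloride or pyridine may add to the activated triple bond, or the enol may close 5-exo to a furanone in place of the 6-endo pyranone. The fallback builds ring C without an ynoyl chloride, from an acylketene and an enamine. It sets out from 5 and returns at 7. Ester 5 is condensed with pyrrolidine (toluene, water removal) to tert-butyl (2E)-3-(pyrrolidin-1-yl)but-2-enoate F6. 4-(Benzyloxy)benzoyl chloride and Meldrum's acid with pyridine give 5-{[4-(benzyloxy)phenyl](hydroxy)methylidene}-2,2-dimethyl-1,3-dioxane-4,6-dione F7. Heating F7 with F6 in toluene at about 100 °C should release the aroylketene 3-[4-(benzyloxy)phenyl]prop-1-ene-1,3-dione F8, which acylates the enamine at carbon. The aryl ketone oxygen then closes onto the enamine carbon with loss of pyrrolidine to give 7.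

3. Step 5. Activation of the hindered, hydrogen-bonded acid may be slow, or the malonate enolate may add in conjugate fashion to the pyranone in competition with acyl substitution. The fallback brings in the two carbons as Meldrum's acid and sets the ester by thermal methanolysis. It sets out from 8 and returns at 12. Acid 8, Meldrum's acid, EDC·HCl and DMAP in CH2Cl2 should give 5-({6-[4-(benzyloxy)phenyl]-2-methyl-4-oxo-4H-pyran-3-yl}(hydroxy)methylidene)-2,2-dimethyl-1,3-dioxane-4,6-dione F9. Refluxing F9 in methanol gives 12.

**Further compounds**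

F1 | step 6 | 3-[4-(benzyloxy)phenyl]-N-methoxy-N-methylprop-2-ynamide | CON(C)C(=O)C#Cc1ccc(OCc2ccccc2)cc1
F2 | step 6 | 1,3,5-tris(methoxymethoxy)benzene | COCOc1cc(OCOC)cc(OCOC)c1
F3 | step 6 | [2,4,6-tris(methoxymethoxy)phenyl]lithium | [Li]c1c(OCOC)cc(OCOC)cc1OCOC
F4 | step 6 | 3-[4-(benzyloxy)phenyl]-1-[2,4,6-tris(methoxymethoxy)phenyl]prop-2-yn-1-one | COCOc1cc(OCOC)c(C(=O)C#Cc2ccc(OCc3ccccc3)cc2)c(OCOC)c1
F5 | step 6 | 3-[4-(benzyloxy)phenyl]-1-(2,4,6-trihydroxyphenyl)prop-2-yn-1-one | O=C(C#Cc1ccc(OCc2ccccc2)cc1)c1c(O)cc(O)cc1O
F6 | step 3 | tert-butyl (2E)-3-(pyrrolidin-1-yl)but-2-enoate | C/C(=C\C(=O)OC(C)(C)C)N1CCCC1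
F7 | step 3 | 5-{[4-(benzyloxy)phenyl](hydroxy)methylidene}-2,2-dimethyl-1,3-dioxane-4,6-dione | CC1(C)OC(=O)C(=C(O)c2ccc(OCc3ccccc3)cc2)C(=O)O1
F8 | step 3 | 3-[4-(benzyloxy)phenyl]prop-1-ene-1,3-dione | O=C=CC(=O)c1ccc(OCc2ccccc2)cc1
F9 | step 5 | 5-({6-[4-(benzyloxy)phenyl]-2-methyl-4-oxo-4H-pyran-3-yl}(hydroxy)methylidene)-2,2-dimethyl-1,3-dioxane-4,6-dione | CC1(C)OC(=O)C(=C(O)c2c(C)oc(-c3ccc(OCc4ccccc4)cc3)cc2=O)C(=O)O1
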